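## Structural features

The target joins four guaiacyl-type C6C3 units into three ring systems. These are a γ-butyrolactone, a 2,3-dihydrobenzofuran (pendant ring A, fused ring C) and an open 3-hydroxy-1,2-diarylpropan-1-one arm linking central ring B to ring D. Lactone Cβ (R) carries the CH2 of ring B, the neighbouring Cα (R) carries the CH2 bound to C5 of ring C, and the two arylmethyl groups are trans. In the dihydrofuran the adjacent centres C2 (S, ring A) and C3 (R, CH2OH) are also trans. The fifth centre, C8' (S), sits on C5 of ring B ortho to the phenol, and is at once benzylic, α to the ring D ketone (C7') and β to a primary hydroxyl (C9'). The fragile groups are this centre (enolisation, retro-aldol loss of formaldehyde, dehydration), the benzylic C2–O1 bond (acid, hydrogenolysis), the lactone with its epimerisable Cα–H (base, hydride) and three oxidisable phenols. The real difficulty is that the three stereochemical clusters are too far apart to relay information, so each needs its own absolute control, and C8' must be made late and then meet only near-neutral reagents. The key step exploits the lactone ring: its carbonyl carbon is the only ring atom without a carbon substituent, O–CH2–Cβ–Cα is the skeleton of an allylic alcohol, and Cα and Cβ each hold one hydrogen and one arylmethyl group, so both can be the carbons of one trisubstituted alkene while C=O comes from carbon monoxide.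

## Logic of the disconnections

**28 to 27.** The three phenolic O–benzyl bonds on rings A, B and D are cut. C8' tolerates neither base nor strong acid, so the last unmasking must be a neutral hydrogenolysis. The gain is that no free phenol is present during the carbenoid, palladium, boron and manganese chemistry. The demand is that every benzyl group sits on a phenol and none on an alcohol, so that cleavage is quick enough to spare the C2–O1 bond and the ketone. Both primary hydroxyls therefore stay free.

**27 to 22 and 23 (through 26 and 25).** The ketone is traced back to a benzylic carbinol and the C9' hydroxymethyl group to an imide carbonyl, and then the C7'–C8' bond is cut. In this form C8' is not yet α to a ketone, and it is created in an auxiliary-controlled aldol addition of predictable sense. Ring D, C7' and the labile centre vanish and a plain arylacetyl imide remains. The forward steps must enolise the imide and not the lactone, reduce the imide and not the lactone, and oxidise the benzylic secondary hydroxyl beside two primary ones.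

**22 to 19 and 21 (21 from 20).** The bond between C5 of ring B and the arm CH2 is cut. It is an aryl–CH2C(=O) bond and can be made by enolate arylation from a halogen that ring B carries from the start. This avoids unmasking a phenol, functionalising ortho to it and protecting it again after the lactone is built. The whole arm is removed. The demand is an enolate equivalent that works without alkoxide or amide base, and a catalyst able to insert into an electron-rich C–Cl bond.

**19 to 18.** The Cα–C(=O) and C(=O)–O bonds are cut and CO is taken out.
- The ring, two bonds and both lactone stereocentres collapse into a flat alkene whose halves can be joined by olefination.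
- Syn delivery of H (to C2) and acyl (to C3), followed by rotation to close the ring, places the C2 arylmethyl cis to the C3 hydrogen. The isomer with the two arylmethyl groups cis is therefore required. Because CH2OH outranks arylmethyl at C2, this isomer is E.
- The demands are geometric purity of 18, palladium ending on C3, one alkene face, and CO capture ahead of β-hydride elimination.
- Three features of 18 serve this: a free allylic hydroxyl for chelation, no alkyl benzyl ether, and chlorine as a handle inert to arylphosphine-ligated palladium.

**18 to 9 and 16 (through 17).** The C2=C3 double bond is cut after raising CH2OH to the ester. This is the most convergent cut, separating the ring B part from the dihydrobenzofuran. A base-free ester-stabilised ylide is chosen over a phosphonate anion because the partner is an enolisable arylacetaldehyde and because E selectivity must be high. One hydride reduction then serves both esters.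

**16 to 13 and 14; 13 to 10 (through 12 and 11).** The ring B CH2–C bond is cut, leading to a benzylic bromide and a commercial ylide. The remaining steps are protection, reduction and bromination. The demand is C-alkylation without external base.

**9 to 7 (through 8).** The bond between the aldehyde carbon and the benzylic CH2 is cut as a one-carbon homologation. The formyl group of the starting arene thereby becomes the future Cα-bound CH2. The ylide must add to the aldehyde faster than it deprotonates the C3 ester.

**7 to 5 (through 6).** The C2–C3 bond of the dihydrofuran is cut. A carbenoid at the future C3 inserts into the ArCH2–O methylene, so ring and C2 configuration arise together from an achiral ether. The ester makes C3 correctable to trans and is the latent CH2OH. The demand is a catalyst that tells the two benzylic hydrogens apart.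

**5 to 3 and 4; 3 to 1 and 2.** The aryl–C(N2) bond and the phenol O–CH2 bond are cut, reaching three commercial compounds. The coupling must keep the diazo group and tolerate the aldehyde.

## Other disconnections considered

**Alternative 1:** The cut is the O1–C2 bond of the dihydrofuran.
- *Forward step.* The 1,3-diol A2 is single at the carbon that becomes C3 but mixed at the benzylic carbinol. On treatment with acid, water leaves the p-hydroxybenzylic position and both epimers merge in quinone methide A3. The ring C phenol then adds to the methide carbon to give trans-dihydrobenzofuran A1.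
- *In favour.* Only one centre has to be set beforehand, by auxiliary chemistry of predictable sense. The carbinol mixture needs no separation, and neither a diazo compound nor rhodium is required.
- *Against.* The methide needs ring A as a free phenol, so A1 emerges with a phenol and an alcohol still to be protected. The arylacetic acid behind A2 is not commercial. The bromide must be extended by two carbons, and A3 can be trapped intermolecularly.
- *Structure.* It addresses the ring built in steps 1–4 and leaves the lactone and C8' open. It makes one bond, one ring and one centre, where step 13 makes two bonds, one ring and two centres.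
- *Mechanism.* Both plans let the trans preference of the ring fix one of the two centres, by ionic closure there and by enolate equilibration in step 4.
- *Balance.* In predictability of absolute sense and in reliability the alternative is the better. In step economy the chosen four steps from 1 and 2 to 7 are shorter by about four. It could replace steps 1–4 without touching the key step.

**Alternative 2:** The cut is the lactone O–CH2 bond, followed by the Cα–CH2 bond.
- *Forward step.* A flavin monooxygenase adds oxygen to prochiral cyclobutanone A5 and lets one of the two enantiotopic CH2 groups migrate, giving β-substituted lactone A4. The enolate of A4 is then alkylated with benzylic bromide A6 anti to the β-substituent to give trans-lactone A7.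
- *In favour.* Desymmetrisation of 3-substituted cyclobutanones is an established reaction class run in water with O2. The trans-selective alkylation is the standard entry to dibenzylbutyrolactones. The route is highly convergent, and the aryl bromide of A7 is a more reactive handle than the chloride of 19, which is a point for the alternative.
- *Against.* A5 needs a ketene [2+2] addition and dechlorination. The enzyme must accept a large lipophilic arene and must show the R preference. The strong base forces protection of the dihydrobenzofuran hydroxyl, and A6 is a labile p-alkoxybenzyl bromide.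
- *Structure.* The two lactone centres are set in two operations instead of one.
- *Mechanism.* Migration within an enzyme-bound Criegee adduct followed by substrate control stands against one face-selective syn addition.
- *Balance.* Step count is about equal, since the savings on the lactone are spent on A5 and A6. In reliability the alternative is clearly the better. The chosen plan offers a base-free closure with both centres from one catalytic event and a one-carbon feedstock.

**Alternative 3:** The cuts are the ring C–C3 bond and the CH2–O bond.
- *Forward step.* The aryl radical from iodide A9 closes 5-exo onto the vinyl group, and the primary radical is captured by TEMPO to give A8.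
- *In favour.* It starts from the same iodoarene as the chosen plan. C2 is set beforehand in an intermolecular etherification for which good asymmetric methods exist. The CH2–O carbon arrives at the alcohol oxidation level, so redox economy is better than in the ester route, and the aldehyde survives.
- *Against.* A9 is an allylic and p-alkoxybenzylic aryl ether prone to ionisation, racemisation and [3,3] shift. The aryl radical can abstract the C2 hydrogen by 1,5-transfer. The N–O bond must be cleaved reductively.
- *Structure and mechanism.* It rivals steps 1–4 only. The cis/trans outcome depends only on a chair-like transition state and cannot be corrected later, whereas the ester of 6 allows equilibration to 7, which is a point for the chosen plan.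
- *Balance.* Step counts to an aldehyde of the type of 7 are about equal, and neither the lactone nor C8' is addressed.

Key step: step 13

Assumption: the sense of induction of Rh2(R-PTTL)4 (step 3) on its substrate is taken by analogy, and the antipode is used if the opposite sense is found. BICP (step 13) is used as the enantiomer that delivers the drawn lactone configuration. Both are available in either mirror-image form.

## Steps

Step 1
Reactants: 1 4-benzyloxy-3-methoxybenzyl alcohol; 2 5-iodovanillin
Product: 3 4-[(4-benzyloxy-3-methoxyphenyl)methoxy]-3-iodo-5-methoxybenzaldehyde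
Conditions: PPh3, DIAD, THF, 0 °C to rt
Reagents that add atoms: none
Why: Mitsunobu etherification; the phenol of 2 is acidified by its para formyl group and the primary electron-rich benzylic alcohol is displaced easily, so the hindered aryl–O–CH2 bond forms without base and without a separate halide step.

Step 2
Reactants: 3 aryl iodide; 4 ethyl diazoacetate
Product: 5 ethyl 2-diazo-2-{2-[(4-benzyloxy-3-methoxyphenyl)methoxy]-5-formyl-3-methoxyphenyl}acetate
Conditions: Pd(PPh3)4 (5 mol %), Ag2CO3, Et3N, toluene, rt
Reagents that add atoms: none
Why: Palladium-catalysed cross-coupling of an aryl iodide with the C–H bond of a diazoacetate, a known route to aryldiazoacetates in which reductive elimination at room temperature outruns loss of N2. The amine is too weak to add 4 to the formyl group and the silver salt takes up iodide.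

Step 3
Reactants: 5 aryldiazoacetate
Product: 6 ethyl (2S,3R)-2-(4-benzyloxy-3-methoxyphenyl)-5-formyl-7-methoxy-2,3-dihydrobenzofuran-3-carboxylate (cis)
Conditions: Rh2(R-PTTL)4 [dirhodium tetrakis(N-phthaloyl-(R)-tert-leucinate)] (1 mol %), toluene, −60 °C
Reagents that add atoms: none
Why: Intramolecular 1,5 C–H insertion of a donor/acceptor rhodium carbenoid into the ArCH2–O methylene forms C2–C3 and closes the dihydrofuran. Dirhodium phthaloyl-tert-leucinate catalysts are known to give cis-2-aryl-2,3-dihydrobenzofuran-3-carboxylates; the catalyst picks one of the two enantiotopic benzylic hydrogens and so sets C2 (S), while C3 is corrected in step 4.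

Step 4
Reactants: 6 cis ester
Product: 7 ethyl (2S,3S)-2-(4-benzyloxy-3-methoxyphenyl)-5-formyl-7-methoxy-2,3-dihydrobenzofuran-3-carboxylate (trans)
Conditions: NaOEt (0.3 equiv), EtOH, 0 °C to rt
Reagents that add atoms: none
Why: Base-mediated epimerisation through the ester enolate moves C3 to the thermodynamically preferred trans arrangement while C2 is untouched. Ethoxide matches the ester, and the protic medium reprotonates the enolate before it can expel the ring oxygen.

Step 5
Reactants: 7 trans ester aldehyde
Product: 8 ethyl (2S,3S)-2-(4-benzyloxy-3-methoxyphenyl)-7-methoxy-5-(2-methoxyvinyl)-2,3-dihydrobenzofuran-3-carboxylate (E/Z mixture)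
Conditions: Ph3P(CH2OMe)Cl, NaHMDS, THF, −78 to 0 °C
Reagents that add atoms: (methoxymethyl)triphenylphosphonium chloride, COC[P+](c1ccccc1)(c1ccccc1)c1ccccc1.[Cl-]
Why: Wittig methoxymethylenation of the aromatic aldehyde. The ylide is preformed with the salt in slight excess over the base and met at low temperature, so carbonyl addition outruns deprotonation at C3, which already holds its thermodynamic configuration.

Step 6
Reactants: 8 enol ether
Product: 9 ethyl (2S,3S)-2-(4-benzyloxy-3-methoxyphenyl)-7-methoxy-5-(2-oxoethyl)-2,3-dihydrobenzofuran-3-carboxylate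
Conditions: 2 M aq. HCl, THF, rt
Reagents that add atoms: water, O
Why: Acid hydrolysis of the enol ether (C-protonation, hydration, loss of methanol) unmasks the arylacetaldehyde; dilute acid at room temperature leaves the ester, the benzyl ether and the C2–O1 bond intact. The aldehyde is used at once.

Step 7
Reactants: 10 5-chlorovanillin
Product: 11 4-benzyloxy-3-chloro-5-methoxybenzaldehyde
Conditions: BnBr, K2CO3, DMF, rt
Reagents that add atoms: benzyl bromide, BrCc1ccccc1
Why: Williamson benzylation of an acidic phenol; the chlorine is the later coupling handle and the benzyl group is the only protection ring B ever needs.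

Step 8
Reactants: 11 aldehyde
Product: 12 (4-benzyloxy-3-chloro-5-methoxyphenyl)methanol
Conditions: NaBH4, MeOH, 0 °C
Reagents that add atoms: none
Why: Borohydride reduction of an aromatic aldehyde; aryl chloride and benzyl ether are inert.

Step 9
Reactants: 12 benzylic alcohol
Product: 13 4-benzyloxy-3-chloro-5-methoxybenzyl bromide
Conditions: PBr3, CH2Cl2, 0 °C
Reagents that add atoms: phosphorus tribromide, BrP(Br)Br
Why: Substitution of a primary benzylic alcohol through its phosphite ester; the ring chlorine tempers the ionisation tendency of the p-alkoxybenzyl bromide, which can therefore be handled.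

Step 10
Reactants: 13 benzylic bromide; 14 (ethoxycarbonylmethylene)triphenylphosphorane
Product: 16 ethyl 3-(4-benzyloxy-3-chloro-5-methoxyphenyl)-2-(triphenylphosphoranylidene)propanoate, via phosphonium bromide 15 (not isolated)
Conditions: 14 (2 equiv), EtOAc, reflux; filter
Reagents that add atoms: none
Why: C-alkylation of the stabilised ylide gives salt 15, which a second equivalent of 14 deprotonates (transylidation), so no external base meets the benzylic halide. The spent salt precipitates.

Step 11
Reactants: 9 arylacetaldehyde; 16 substituted ylide
Product: 17 ethyl (2S,3S)-2-(4-benzyloxy-3-methoxyphenyl)-5-[(2E)-3-(4-benzyloxy-3-chloro-5-methoxybenzyl)-4-ethoxy-4-oxobut-2-en-1-yl]-7-methoxy-2,3-dihydrobenzofuran-3-carboxylate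
Conditions: CH2Cl2, rt to 40 °C
Reagents that add atoms: none
Why: Wittig olefination with an α-substituted ester-stabilised ylide strongly favours the alkene with the ester trans to the aldehyde residue, that is E with both arylmethyl groups cis. The salt-free neutral medium spares the enolisable aldehyde and gives no base to move the double bond toward ring C.

Step 12
Reactants: 17 diester
Product: 18 (2E)-2-(4-benzyloxy-3-chloro-5-methoxybenzyl)-4-[(2S,3R)-2-(4-benzyloxy-3-methoxyphenyl)-3-(hydroxymethyl)-7-methoxy-2,3-dihydrobenzofuran-5-yl]but-2-en-1-ol
Conditions: DIBAL-H (5 equiv), CH2Cl2, −78 to 0 °C; Rochelle salt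
Reagents that add atoms: none
Why: DIBAL-H reduces the conjugated ester by 1,2-addition and the C3 ester in the same operation, without touching alkene geometry, aryl chloride or benzyl ethers. C3 becomes R only through the change of priorities.

Step 13
Reactants: 18 E-allylic alcohol
Product: 19 (3R,4R)-4-(4-benzyloxy-3-chloro-5-methoxybenzyl)-3-{[(2S,3R)-2-(4-benzyloxy-3-methoxyphenyl)-3-(hydroxymethyl)-7-methoxy-2,3-dihydrobenzofuran-5-yl]methyl}dihydrofuran-2(3H)-one
Conditions: Pd(OAc)2 (5 mol %), BICP (10 mol %, as the single enantiomer that gives 19), CO/H2 (1:1, 55 bar), CH2Cl2, 80 °C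
Reagents that add atoms: carbon monoxide, [C-]#[O+]
Why: Proposed new method: under CO/H2 the Pd(OAc)2/bisphosphine mixture forms a divalent palladium hydride that binds the alkene of 18 with help from the allylic hydroxyl and adds syn, H to the fully substituted C2 and Pd to C3, because a tertiary alkylpalladium is disfavoured and only the C3 acyl can reach a five-membered ring. CO then inserts into the C3–Pd bond with retention and the tethered primary hydroxyl attacks the acylpalladium carbon in a 5-exo-trig acyl capture that closes the lactone, makes the Cα–C(=O) and C(=O)–O bonds and returns the hydride, so only CO is consumed. The closest known reaction type is the palladium/1,4-bisphosphine cyclocarbonylation of simpler allylic alcohols (1,1-disubstituted or aryl-conjugated alkenes, mostly tertiary carbinols) to γ-butyrolactones; a primary, non-conjugated, trisubstituted allylic alcohol flanked by two benzylic CH2 groups lies outside that scope. Relative configuration follows from alkene geometry: H and acyl arrive on one face, so the E alkene with its arylmethyl groups cis maps onto the trans lactone, and any cis material can be drained to trans with mild base because Cα is epimerisable. Absolute configuration at Cβ (R) and Cα (R) is fixed by the alkene face that the seven-membered BICP chelate leaves open; the dihydrobenzofuran centres are too remote to interfere, and a wrong-face product is a separable diastereomer. The selectivity needed is CO capture of the secondary alkylpalladium ahead of β-hydride elimination toward C4 and chain walking to ring C, which is served by high CO pressure, moderate temperature and the five-membered O-to-Pd chelate of the free hydroxyl that fills the cis site. The aryl chloride, the aryl benzyl ethers and the remote hydroxyl are spectators: arylphosphine-ligated palladium does not insert into an electron-rich C–Cl bond at this temperature, CO suppresses heterogeneous hydrogenolysis, and intramolecular acyl capture outruns the intermolecular one.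

Step 14
Reactants: 20 (R)-3-acetyl-4-benzyloxazolidin-2-one
Product: 21 (R)-4-benzyl-3-[1-(trimethylsilyloxy)vinyl]oxazolidin-2-one
Conditions: TMSOTf, Et3N, CH2Cl2, 0 °C; pentane extraction, used crude
Reagents that add atoms: trimethylsilyl triflate, C[Si](C)(C)OS(=O)(=O)C(F)(F)F
Why: Soft enolisation and O-silylation of the imide gives the silyl ketene N,O-acetal without ever forming a free acetyl-imide enolate, which would self-condense.

Step 15
Reactants: 19 chloro lactone; 21 silyl ketene N,O-acetal
Product: 22 (4R)-4-benzyl-3-{[ring B aryl]acetyl}oxazolidin-2-one (19 with the ring B C5–Cl replaced by CH2C(=O)N of the auxiliary)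
Conditions: Pd(dba)2 (5 mol %), P(t-Bu)3 (10 mol %), ZnF2, 21 (3 equiv), DMF, 85 °C
Reagents that add atoms: none
Why: Palladium-catalysed α-arylation of the silyl enolate of an imide with zinc fluoride as activator, a near-neutral form of enolate arylation known for oxazolidinone imides; P(t-Bu)3 belongs to the ligand class that brings electron-rich chloroarenes into enolate arylation. No alkoxide or amide base is present, so the lactone and its Cα–H are safe, and the excess of 21 covers any loss to the free hydroxyl.

Step 16
Reactants: 22 arylacetyl imide; 23 4-benzyloxy-3-methoxybenzaldehyde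
Product: 25 (4R)-4-benzyl-3-[(2R,3R)-3-(4-benzyloxy-3-methoxyphenyl)-3-hydroxy-2-(ring B aryl of 22)propanoyl]oxazolidin-2-one, via boron enolate 24 (not isolated)
Conditions: Bu2BOTf (2.3 equiv), Et3N (2.8 equiv), CH2Cl2, −78 to 0 °C; 23, −78 to 0 °C; pH 7 buffer, MeOH, H2O2, 0 °C
Reagents that add atoms: none
Why: Evans syn aldol; Bu2BOTf/Et3N enolises the far more acidic arylacetyl imide to Z boron enolate 24 (the free hydroxyl is held as its borinate), which adds to 23 through a closed chair transition state on the face away from the auxiliary benzyl group. The R auxiliary gives 8'R in the imide, the spatial arrangement that reads 8'S once C9' is CH2OH; the carbinol centre (7'R) is erased in step 18.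

Step 17
Reactants: 25 aldol imide
Product: 26 (1R,2S)-1-(4-benzyloxy-3-methoxyphenyl)-2-(ring B aryl of 22)propane-1,3-diol (triol with the dihydrobenzofuran CH2OH)
Conditions: NaBH4, THF–H2O (4:1), 0 °C to rt
Reagents that add atoms: none
Why: Reductive removal of the auxiliary; the activated exocyclic imide carbonyl is reduced by NaBH4 in wet THF under conditions in which an α-substituted γ-butyrolactone reacts only slowly. C8' is not α to a ketone at this stage and keeps its configuration.

Step 18
Reactants: 26 triol
Product: 27 tri-O-benzyl ether of the target (8'S ketone; benzyl on the phenols of rings A, B and D)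
Conditions: activated MnO2 (20 equiv), CH2Cl2, rt
Reagents that add atoms: none
Why: MnO2 oxidises benzylic alcohols and leaves saturated primary alcohols alone, so only the p-alkoxy-activated C7' carbinol reacts. The medium is neutral and aprotic, which protects the newly acidified C8'–H.

Step 19
Reactants: 27 tribenzyl ether
Product: 28 target CNP0111438.1
Conditions: H2 (1 atm), 10 % Pd/C, EtOAc–EtOH, rt, stopped at full conversion
Reagents that add atoms: none
Why: Hydrogenolysis of three aryl benzyl ethers, the fastest class of benzyl cleavage, under neutral conditions that neither epimerise C8' nor open the lactone. The short exposure spares the C2–O1 bond and the electron-rich aryl ketone.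

## Compound list

1 | 4-benzyloxy-3-methoxybenzyl alcohol | COc1cc(CO)ccc1OCc1ccccc1 | starting material
2 | 5-iodovanillin | COc1cc(C=O)cc(I)c1O | starting material
3 | 4-[(4-benzyloxy-3-methoxyphenyl)methoxy]-3-iodo-5-methoxybenzaldehyde | COc1cc(C=O)cc(I)c1OCc1ccc(OCc2ccccc2)c(OC)c1 | intermediate
4 | ethyl diazoacetate | CCOC(=O)C=[N+]=[N-] | starting material
5 | ethyl 2-diazo-2-{2-[(4-benzyloxy-3-methoxyphenyl)methoxy]-5-formyl-3-methoxyphenyl}acetate | CCOC(=O)C(=[N+]=[N-])c1cc(C=O)cc(OC)c1OCc1ccc(OCc2ccccc2)c(OC)c1 | intermediate
6 | ethyl (2S,3R)-2-(4-benzyloxy-3-methoxyphenyl)-5-formyl-7-methoxy-2,3-dihydrobenzofuran-3-carboxylate (cis) | O=Cc1cc(OC)c2c(c1)[C@@H](C(=O)OCC)[C@@H](c1ccc(OCc3ccccc3)c(OC)c1)O2 | intermediate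
7 | ethyl (2S,3S)-2-(4-benzyloxy-3-methoxyphenyl)-5-formyl-7-methoxy-2,3-dihydrobenzofuran-3-carboxylate (trans) | O=Cc1cc(OC)c2c(c1)[C@H](C(=O)OCC)[C@@H](c1ccc(OCc3ccccc3)c(OC)c1)O2 | intermediate
8 | ethyl (2S,3S)-2-(4-benzyloxy-3-methoxyphenyl)-7-methoxy-5-(2-methoxyvinyl)-2,3-dihydrobenzofuran-3-carboxylate (E/Z mixture) | COC=Cc1cc(OC)c2c(c1)[C@H](C(=O)OCC)[C@@H](c1ccc(OCc3ccccc3)c(OC)c1)O2 | intermediate
9 | ethyl (2S,3S)-2-(4-benzyloxy-3-methoxyphenyl)-7-methoxy-5-(2-oxoethyl)-2,3-dihydrobenzofuran-3-carboxylate | O=CCc1cc(OC)c2c(c1)[C@H](C(=O)OCC)[C@@H](c1ccc(OCc3ccccc3)c(OC)c1)O2 | intermediate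
10 | 5-chlorovanillin | COc1cc(C=O)cc(Cl)c1O | starting material
11 | 4-benzyloxy-3-chloro-5-methoxybenzaldehyde | COc1cc(C=O)cc(Cl)c1OCc1ccccc1 | intermediate
12 | (4-benzyloxy-3-chloro-5-methoxyphenyl)methanol | COc1cc(CO)cc(Cl)c1OCc1ccccc1 | intermediate
13 | 4-benzyloxy-3-chloro-5-methoxybenzyl bromide | COc1cc(CBr)cc(Cl)c1OCc1ccccc1 | intermediate
14 | (ethoxycarbonylmethylene)triphenylphosphorane | CCOC(=O)C=P(c1ccccc1)(c1ccccc1)c1ccccc1 | starting material
15 | [1-ethoxy-3-(4-benzyloxy-3-chloro-5-methoxyphenyl)-1-oxopropan-2-yl]triphenylphosphonium bromide | CCOC(=O)C(Cc1cc(Cl)c(OCc2ccccc2)c(OC)c1)[P+](c1ccccc1)(c1ccccc1)c1ccccc1.[Br-] | intermediate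
16 | ethyl 3-(4-benzyloxy-3-chloro-5-methoxyphenyl)-2-(triphenylphosphoranylidene)propanoate | CCOC(=O)C(Cc1cc(Cl)c(OCc2ccccc2)c(OC)c1)=P(c1ccccc1)(c1ccccc1)c1ccccc1 | intermediate
17 | E-enoate diester (ester trans to the ring C CH2; 2S,3S in the dihydrobenzofuran) | CCOC(=O)/C(Cc1cc(Cl)c(OCc2ccccc2)c(OC)c1)=C/Cc1cc(OC)c2c(c1)[C@H](C(=O)OCC)[C@@H](c1ccc(OCc3ccccc3)c(OC)c1)O2 | intermediate
18 | E-allylic alcohol, precursor of the key step (2S,3R in the dihydrobenzofuran) | OC/C(Cc1cc(Cl)c(OCc2ccccc2)c(OC)c1)=C/Cc1cc(OC)c2c(c1)[C@H](CO)[C@@H](c1ccc(OCc3ccccc3)c(OC)c1)O2 | intermediate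
19 | (3R,4R)-trans-dibenzylbutyrolactone, product of the key step | COc1cc(C[C@H]2COC(=O)[C@@H]2Cc2cc(OC)c3c(c2)[C@H](CO)[C@@H](c2ccc(OCc4ccccc4)c(OC)c2)O3)cc(Cl)c1OCc1ccccc1 | intermediate
20 | (R)-3-acetyl-4-benzyloxazolidin-2-one | CC(=O)N1[C@H](Cc2ccccc2)COC1=O | starting material
21 | (R)-4-benzyl-3-[1-(trimethylsilyloxy)vinyl]oxazolidin-2-one | C=C(O[Si](C)(C)C)N1[C@H](Cc2ccccc2)COC1=O | intermediate
22 | ring B arylacetyl imide of (R)-4-benzyloxazolidin-2-one | COc1cc(C[C@H]2COC(=O)[C@@H]2Cc2cc(OC)c3c(c2)[C@H](CO)[C@@H](c2ccc(OCc4ccccc4)c(OC)c2)O3)cc(CC(=O)N2[C@H](Cc3ccccc3)COC2=O)c1OCc1ccccc1 | intermediate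
23 | 4-benzyloxy-3-methoxybenzaldehyde | COc1cc(C=O)ccc1OCc1ccccc1 | starting material
24 | Z dibutylboron enolate of 22 with the primary hydroxyl as dibutylborinate | CCCCB(CCCC)O/C(N1[C@H](Cc2ccccc2)COC1=O)=C\c1cc(C[C@H]2COC(=O)[C@@H]2Cc2cc(OC)c3c(c2)[C@H](COB(CCCC)CCCC)[C@@H](c2ccc(OCc4ccccc4)c(OC)c2)O3)cc(OC)c1OCc1ccccc1 | intermediate
25 | syn-aldol imide (7'R,8'R) | COc1cc([C@H](O)[C@H](C(=O)N2[C@H](Cc3ccccc3)COC2=O)c2cc(C[C@H]3COC(=O)[C@@H]3Cc3cc(OC)c4c(c3)[C@H](CO)[C@@H](c3ccc(OCc5ccccc5)c(OC)c3)O4)cc(OC)c2OCc2ccccc2)ccc1OCc1ccccc1 | intermediate
26 | triol with the (7'R,8'S)-1,3-diol arm | COc1cc([C@H](O)[C@H](CO)c2cc(C[C@H]3COC(=O)[C@@H]3Cc3cc(OC)c4c(c3)[C@H](CO)[C@@H](c3ccc(OCc5ccccc5)c(OC)c3)O4)cc(OC)c2OCc2ccccc2)ccc1OCc1ccccc1 | intermediate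
27 | tri-O-benzyl ether of the target (8'S) | COc1cc(C(=O)[C@H](CO)c2cc(C[C@H]3COC(=O)[C@@H]3Cc3cc(OC)c4c(c3)[C@H](CO)[C@@H](c3ccc(OCc5ccccc5)c(OC)c3)O4)cc(OC)c2OCc2ccccc2)ccc1OCc1ccccc1 | intermediate
28 | CNP0111438.1 | COc1cc(C(=O)[C@H](CO)c2cc(C[C@H]3COC(=O)[C@@H]3Cc3cc(OC)c4c(c3)[C@H](CO)[C@@H](c3ccc(O)c(OC)c3)O4)cc(OC)c2O)ccc1O | target

## Step count and least certain steps

Total: 19 steps. Longest linear sequence: 14 steps (1–6, 11–13, 15–19). Side branches: steps 7–10 and step 14.

**Step 13 (key step, the only step beyond known chemistry).**
- *Risk.* The most likely failure is β-hydride elimination of the secondary alkylpalladium toward C4. This would lead to migration of the double bond into conjugation with ring C and then carbonylation at the wrong carbon, or no carbonylation at all. Ionisation of the primary allylic alcohol by zerovalent palladium and weak discrimination of the alkene faces are the next concerns.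
- *Fallback.* It runs from 18 back to 19 and keeps the syn-addition logic with known reactions. Both hydroxyls are silylated (TBSCl, imidazole) to the bis-silyl ether F1. Asymmetric hydroboration with the matched enantiomer of monoisopinocampheylborane puts boron on C3 and hydrogen on C2 from one face, and acetaldehyde followed by pinacol gives the secondary pinacol boronate F2. Matteson homologation (LiCHCl2, ZnCl2) inserts the missing carbon with retention to give the α-chloroboronate F3. Buffered NaClO2 oxidises this to the carboxylic acid F4. Aqueous HF in MeCN removes both silyl groups, and the γ-hydroxy acid closes to 19.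

**Step 15.**
- *Risk.* Oxidative addition into the hindered, electron-rich C–Cl bond may be slow. The silyl enolate would then be lost by protodesilylation, or the auxiliary would be shed thermally, before coupling occurs.
- *Fallback.* It runs from 19 back to 22 with reversed polarity. Miyaura borylation (Pd2(dba)3, XPhos, B2pin2, KOAc, dioxane) gives the ring B pinacol boronate F5. This is joined by Suzuki–Miyaura coupling (Pd(OAc)2, P(o-tol)3, K3PO4, THF–H2O, rt) to the α-bromo imide F6, made from lithiated (R)-4-benzyloxazolidin-2-one and bromoacetyl bromide.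

**Step 3.**
- *Risk.* The strongly donor-substituted benzylic C–H bond may react by stepwise hydride transfer, which would erode enantio- and diastereocontrol. Capture of the carbenoid by the formyl oxygen is a minor risk. Residual wrong enantiomer becomes a separable diastereomer after step 13, which softens the problem.
- *Fallback.* It runs from 5 back to 7 and replaces asymmetric catalysis by resolution. Insertion with Rh2(OAc)4 gives 6 together with its enantiomer F7. Ethoxide equilibration gives 7 together with its enantiomer F8. The pair is separated by preparative chromatography on a chiral stationary phase.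

**Step 2.**
- *Risk.* The ortho alkoxy group may slow the coupling so far that loss of nitrogen from the palladium-bound diazo unit takes over.
- *Fallback.* It runs from 3 back to 5 and builds the arylacetate first. The aldehyde is masked (HC(OMe)3, cat. TsOH, MeOH) as the dimethyl acetal F9. Negishi-type coupling with the Reformatsky reagent BrZnCH2CO2Et (Pd(dba)2, Q-phos, THF, rt) gives the arylacetate F10. Diazo transfer (p-ABSA, DBU, MeCN) gives the diazo acetal F11, and PPTS in wet acetone releases 5.

**Step 18.**
- *Risk.* Conversion of the hindered carbinol may be sluggish. The long contact times then needed could allow enolisation at C8', retro-aldol cleavage or dehydration on the oxide surface.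
- *Fallback.* It runs from 26 back to 27 through a protected series. Both primary hydroxyls are silylated selectively (TBSCl, imidazole, 0 °C) to the bis-silyl ether F12. The remaining benzylic alcohol is oxidised quickly in solution with Dess–Martin periodinane buffered by NaHCO3 to the silylated ketone F13. HF·pyridine then returns 27.

## Further compounds

F1 | step 13 | bis(tert-butyldimethylsilyl) ether of 18 | CC(C)(C)[Si](C)(C)OC/C(Cc1cc(Cl)c(OCc2ccccc2)c(OC)c1)=C/Cc1cc(OC)c2c(c1)[C@H](CO[Si](C)(C)C(C)(C)C)[C@@H](c1ccc(OCc3ccccc3)c(OC)c1)O2
F2 | step 13 | secondary pinacol boronate (boron on the future Cα) | COc1cc(C[C@@H](CO[Si](C)(C)C(C)(C)C)[C@H](B2OC(C)(C)C(C)(C)O2)Cc2cc(OC)c3c(c2)[C@H](CO[Si](C)(C)C(C)(C)C)[C@@H](c2ccc(OCc4ccccc4)c(OC)c2)O3)cc(Cl)c1OCc1ccccc1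
F3 | step 13 | homologated α-chloroboronate (chloride-bearing carbon unassigned) | COc1cc(C[C@@H](CO[Si](C)(C)C(C)(C)C)[C@H](C(Cl)B2OC(C)(C)C(C)(C)O2)Cc2cc(OC)c3c(c2)[C@H](CO[Si](C)(C)C(C)(C)C)[C@@H](c2ccc(OCc4ccccc4)c(OC)c2)O3)cc(Cl)c1OCc1ccccc1
F4 | step 13 | bis-silylated γ-hydroxy acid precursor of 19 | COc1cc(C[C@@H](CO[Si](C)(C)C(C)(C)C)[C@H](C(=O)O)Cc2cc(OC)c3c(c2)[C@H](CO[Si](C)(C)C(C)(C)C)[C@@H](c2ccc(OCc4ccccc4)c(OC)c2)O3)cc(Cl)c1OCc1ccccc1
F5 | step 15 | ring B pinacol boronate of the lactone | COc1cc(C[C@H]2COC(=O)[C@@H]2Cc2cc(OC)c3c(c2)[C@H](CO)[C@@H](c2ccc(OCc4ccccc4)c(OC)c2)O3)cc(B2OC(C)(C)C(C)(C)O2)c1OCc1ccccc1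
F6 | step 15 | (R)-4-benzyl-3-(bromoacetyl)oxazolidin-2-one | O=C(CBr)N1[C@H](Cc2ccccc2)COC1=O
F7 | step 3 | enantiomer of 6 (2R,3S) | O=Cc1cc(OC)c2c(c1)[C@H](C(=O)OCC)[C@H](c1ccc(OCc3ccccc3)c(OC)c1)O2
F8 | step 3 | enantiomer of 7 (2R,3R) | O=Cc1cc(OC)c2c(c1)[C@@H](C(=O)OCC)[C@H](c1ccc(OCc3ccccc3)c(OC)c1)O2
F9 | step 2 | dimethyl acetal of 3 | COC(OC)c1cc(I)c(OCc2ccc(OCc3ccccc3)c(OC)c2)c(OC)c1
F10 | step 2 | ethyl 2-{2-[(4-benzyloxy-3-methoxyphenyl)methoxy]-5-(dimethoxymethyl)-3-methoxyphenyl}acetate | CCOC(=O)Cc1cc(C(OC)OC)cc(OC)c1OCc1ccc(OCc2ccccc2)c(OC)c1
F11 | step 2 | dimethyl acetal of 5 | CCOC(=O)C(=[N+]=[N-])c1cc(C(OC)OC)cc(OC)c1OCc1ccc(OCc2ccccc2)c(OC)c1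
F12 | step 18 | bis(tert-butyldimethylsilyl) ether of 26 (both primary hydroxyls) | COc1cc([C@H](O)[C@H](CO[Si](C)(C)C(C)(C)C)c2cc(C[C@H]3COC(=O)[C@@H]3Cc3cc(OC)c4c(c3)[C@H](CO[Si](C)(C)C(C)(C)C)[C@@H](c3ccc(OCc5ccccc5)c(OC)c3)O4)cc(OC)c2OCc2ccccc2)ccc1OCc1ccccc1
F13 | step 18 | bis(tert-butyldimethylsilyl) ether of 27 | COc1cc(C(=O)[C@H](CO[Si](C)(C)C(C)(C)C)c2cc(C[C@H]3COC(=O)[C@@H]3Cc3cc(OC)c4c(c3)[C@H](CO[Si](C)(C)C(C)(C)C)[C@@H](c3ccc(OCc5ccccc5)c(OC)c3)O4)cc(OC)c2OCc2ccccc2)ccc1OCc1ccccc1
A1 | alternative 1 | (2S,3R)-5-bromo-2-(4-hydroxy-3-methoxyphenyl)-3-(hydroxymethyl)-7-methoxy-2,3-dihydrobenzofuran | Brc1cc(OC)c2c(c1)[C@H](CO)[C@@H](c1ccc(O)c(OC)c1)O2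
A2 | alternative 1 | 2-(5-bromo-2-hydroxy-3-methoxyphenyl)-1-(4-hydroxy-3-methoxyphenyl)propane-1,3-diol (single at C2, both carbinol epimers) | Brc1cc(OC)c(O)c(c1)[C@H](CO)C(O)c1ccc(O)c(OC)c1
A3 | alternative 1 | para-quinone methide from A2 | Brc1cc(OC)c(O)c(c1)[C@H](CO)C=C1C=CC(=O)C(OC)=C1
A4 | alternative 2 | (R)-4-(4-benzyloxy-3-bromo-5-methoxybenzyl)dihydrofuran-2(3H)-one | Brc1cc(C[C@H]2COC(=O)C2)cc(OC)c1OCc1ccccc1
A5 | alternative 2 | 3-(4-benzyloxy-3-bromo-5-methoxybenzyl)cyclobutanone | Brc1cc(CC2CC(=O)C2)cc(OC)c1OCc1ccccc1
A6 | alternative 2 | (2S,3R)-5-(bromomethyl)-2-(4-benzyloxy-3-methoxyphenyl)-3-(tert-butyldimethylsilyloxymethyl)-7-methoxy-2,3-dihydrobenzofuran | BrCc1cc(OC)c2c(c1)[C@H](CO[Si](C)(C)C(C)(C)C)[C@@H](c1ccc(OCc3ccccc3)c(OC)c1)O2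
A7 | alternative 2 | (3R,4R)-trans-lactone from alkylation of A4 with A6 | Brc1cc(C[C@H]2COC(=O)[C@@H]2Cc2cc(OC)c3c(c2)[C@H](CO[Si](C)(C)C(C)(C)C)[C@@H](c2ccc(OCc4ccccc4)c(OC)c2)O3)cc(OC)c1OCc1ccccc1
A8 | alternative 3 | (2S,3R)-2-(4-benzyloxy-3-methoxyphenyl)-7-methoxy-3-[(2,2,6,6-tetramethylpiperidin-1-yl)oxymethyl]-2,3-dihydrobenzofuran-5-carbaldehyde | O=Cc1cc(OC)c2c(c1)[C@H](CON3C(C)(C)CCCC3(C)C)[C@@H](c1ccc(OCc3ccccc3)c(OC)c1)O2
A9 | alternative 3 | 4-{[(1S)-1-(4-benzyloxy-3-methoxyphenyl)prop-2-en-1-yl]oxy}-3-iodo-5-methoxybenzaldehyde | O=Cc1cc(OC)c(O[C@@H](C=C)c2ccc(OCc3ccccc3)c(OC)c2)c(I)c1
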